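**Plan**

1. Retrosynthesis (numbering of the 3,7-dioxabicyclo[3.3.0]octane core: C-1 carbinol bridgehead, C-2 ArCH next to it, O-3, C-4, C-5 CH bridgehead, C-6 ArCH, O-7, C-8): the benzylic C–H bonds at C-2 and C-6 are cut first (aryl lactol reduction), then both aryl–C bonds (one aryllithium used twice on a bislactone), then the C-4–C-5 bond and the O-3–C-2 lactone bond, and last the C-1–C-5 and O-7–C-6 bonds.
2. Forward: a silyl-protected hydroxypyruvate ester (C-2/C-1/C-8) and a thioacetate silyl ketene acetal (C-5/C-6) are joined by a catalytic enantioselective aldol, and the C-8 hydroxyl lactonises onto C-6 to close the C-5/C-6/O-7/C-8/C-1 ring. Hydroxymethylation at C-5 and a second lactonisation close the C-1/C-2/O-3/C-4/C-5 ring; both aryl groups are added, both lactols are reduced, and debenzylation ends the route.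
3. Enabling feature: C-1 is a tertiary carbinol flanked by an oxymethylene (C-8) and an oxygenated carbon (C-2), so it is the keto carbon of a hydroxypyruvate; C-5/C-6 is an acetate unit whose carbonyl carbon C-6 is γ to O-7, so the first ring is a γ-lactone. The two aryl groups are identical.
4. Stereochemistry: C-1 comes from the chiral copper bis(oxazoline) catalyst; C-5 from reaction anti to the C-1 alkoxide, locked by the cis ring fusion; C-2 and C-6 from hydride delivery to the convex face of the cis-fused oxocarbenium ions, which leaves both aryl groups on the concave face (trans to 1-OH and 5-H), as in the target.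

Key step: step 4

Assumption: keto ester 3 is taken to bind the copper catalyst as a pyruvate ester does (two-point chelation through the keto and ester carbonyls), so the established facial sense of the tert-butyl-box catalysts carries over.

**Step 1**
Reactants: 1 methyl 2-(hydroxymethyl)prop-2-enoate
Product: 2 methyl 2-({[tert-butyl(dimethyl)silyl]oxy}methyl)prop-2-enoate
Conditions: TBSCl, imidazole, DMF, 0 °C to rt
Reagents that add atoms: tert-butyl(chloro)dimethylsilane, CC(C)(C)[Si](C)(C)Cl
Why: Imidazole-promoted silylation of a primary alcohol (standard TBS protection); the bulky silyl ether later keeps this oxygen from competing for the Lewis acid.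

**Step 2**
Reactants: 2 methyl 2-({[tert-butyl(dimethyl)silyl]oxy}methyl)prop-2-enoate
Product: 3 methyl 3-{[tert-butyl(dimethyl)silyl]oxy}-2-oxopropanoate
Conditions: O3, CH2Cl2/MeOH, −78 °C; then Me2S, −78 °C to rt
Reagents that add atoms: ozone, [O-][O+]=O
Why: Ozonolysis of the 1,1-disubstituted alkene with reductive work-up removes the methylene carbon and leaves the vicinal keto ester; no stereocenter is formed.

**Step 3**
Reactants: 4 S-tert-butyl ethanethioate
Product: 5 tert-butyl 1-[(trimethylsilyl)oxy]ethenyl sulfide
Conditions: LiN(i-Pr)2 (LDA), THF, −78 °C; then Me3SiCl, −78 °C to rt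
Reagents that add atoms: chlorotrimethylsilane, C[Si](C)(C)Cl
Why: Kinetic enolisation of the thioester and O-silylation give the silyl ketene acetal (standard preparation of a Mukaiyama aldol donor).

**Step 4**
Reactants: 3 methyl 3-{[tert-butyl(dimethyl)silyl]oxy}-2-oxopropanoate; 5 tert-butyl 1-[(trimethylsilyl)oxy]ethenyl sulfide
Product: 8 methyl (3S)-3-hydroxy-5-oxooxolane-3-carboxylate, via silylated aldol adduct 6 (not isolated), via dihydroxy thioester 7 (not isolated)
Conditions: Cu((R,R)-t-Bu-box)(OTf)2 (10 mol%; box = 2,2'-(propane-2,2-diyl)bis(4-tert-butyl-4,5-dihydro-1,3-oxazole)), THF, −78 °C; then 48% aq HF, MeCN, 0 °C to rt; then TsOH·H2O (cat.), PhMe, 50 °C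
Reagents that add atoms: none
Why: The divalent copper bis(oxazoline) complex binds keto ester 3 as a five-membered chelate through its keto and ester carbonyl oxygens, and silyl ketene acetal 5 adds to the activated keto carbon through an open transition state with silyl transfer to the aldolate, which forms the C-1–C-5 bond (catalytic enantioselective Mukaiyama aldol; the closest known case is the copper tert-butyl-box addition of thioacetate silyl ketene acetals to pyruvate esters). HF then removes both silyl groups, and the freed C-8 hydroxyl attacks the thioester carbon in a 5-exo-trig acyl substitution with loss of thiol, which forms the O-7–C-6 bond and closes the C-5/C-6/O-7/C-8/C-1 ring as a γ-lactone. The one new stereocenter, C-1, is set by the catalyst: the (S,S)-ligand is known to direct attack to the Si face of chelated pyruvates, so the (R,R)-ligand should expose the Re face of 3 and give the (S)-carbinol. The step needs enantiofacial selectivity and chemoselectivity for the keto group, both secured by the 1,2-dicarbonyl chelate, while the bulky TBS ether keeps the β-oxygen from acting as a third donor. Ring closure is unambiguous because the only other acyl group, the methyl ester on C-1, could give only a β-lactone with the C-8 hydroxyl.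

**Step 5**
Reactants: 8 methyl (3S)-3-hydroxy-5-oxooxolane-3-carboxylate
Product: 10 (1S,5S)-1-hydroxy-3,7-dioxabicyclo[3.3.0]octane-2,6-dione, via hydroxymethyl lactone 9 (not isolated)
Conditions: LiN(i-Pr)2 (2.2 equiv), THF, −78 °C; CH2O (gas), −78 to −20 °C; aq NH4Cl; then TsOH·H2O (cat.), PhMe, 50 °C
Reagents that add atoms: formaldehyde, C=O
Why: Double deprotonation gives the alkoxide–enolate dianion of the β-hydroxy lactone, which should take up formaldehyde anti to the O–Li group (aldol hydroxymethylation in the manner of Fráter–Seebach dianion reactions of malate-type β-hydroxy esters); the new CH2OH then lies cis to the ester and lactonises to the cis-fused bislactone, fixing C-5 with its H cis to 1-OH.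

**Step 6**
Reactants: 10 (1S,5S)-1-hydroxy-3,7-dioxabicyclo[3.3.0]octane-2,6-dione; 11 1-(benzyloxy)-4-bromo-2-methoxybenzene
Product: 13 (1S,5S)-2,6-bis[4-(benzyloxy)-3-methoxyphenyl]-3,7-dioxabicyclo[3.3.0]octane-1,2,6-triol, via aryllithium 12 (not isolated)
Conditions: 11 (3.5 equiv), n-BuLi (3.4 equiv), THF, −78 °C; add 10, −78 to −40 °C; aq NH4Cl
Reagents that add atoms: none
Why: Bromine–lithium exchange gives aryllithium 12, which first deprotonates the tertiary OH and then adds once to each γ-lactone carbonyl to give tetrahedral lithium lactolates that hold at low temperature (aryllithium addition to lactones, as in C-aryl glycoside synthesis); both aryl–carbon bonds are made together because the aryl groups are identical, and the lactol centres (anomer mixture, in equilibrium with open keto alcohol forms) need no control.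

**Step 7**
Reactants: 13 (1S,5S)-2,6-bis[4-(benzyloxy)-3-methoxyphenyl]-3,7-dioxabicyclo[3.3.0]octane-1,2,6-triol
Product: 14 (1S,2S,5R,6R)-2,6-bis[4-(benzyloxy)-3-methoxyphenyl]-3,7-dioxabicyclo[3.3.0]octan-1-ol
Conditions: Et3SiH (6 equiv), BF3·OEt2 (3 equiv), CH2Cl2, −78 °C; quench with Et3N then aq NaHCO3 at −78 °C
Reagents that add atoms: none
Why: BF3 ionises each aryl lactol to a cyclic oxocarbenium ion and Et3SiH delivers hydride to its convex face, the concave face being blocked by the other ring (ionic reduction of lactols, as used for endo-aryl furofurans and C-aryl glycosides), so H-2 and H-6 enter cis to 1-OH and 5-H and both aryl groups end up on the concave face; low temperature and the cold basic quench guard against acid epimerisation of the benzylic ethers.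

**Step 8**
Reactants: 14 (1S,2S,5R,6R)-2,6-bis[4-(benzyloxy)-3-methoxyphenyl]-3,7-dioxabicyclo[3.3.0]octan-1-ol
Product: 15 (1S,2S,5R,6R)-2,6-bis(4-hydroxy-3-methoxyphenyl)-3,7-dioxabicyclo[3.3.0]octan-1-ol
Conditions: H2 (1 atm), Pd/C (10%), EtOAc, rt
Reagents that add atoms: none
Why: Hydrogenolysis of the two aryl benzyl ethers over Pd/C under neutral conditions (standard O-debenzylation) should free both phenols; the ring benzylic C–O bonds cleave more slowly without acid, and the reaction is stopped after uptake of two equivalents of hydrogen.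

**Compound list**

1 | methyl 2-(hydroxymethyl)prop-2-enoate | C=C(CO)C(=O)OC | starting material
2 | methyl 2-({[tert-butyl(dimethyl)silyl]oxy}methyl)prop-2-enoate | C=C(CO[Si](C)(C)C(C)(C)C)C(=O)OC | intermediate
3 | methyl 3-{[tert-butyl(dimethyl)silyl]oxy}-2-oxopropanoate | COC(=O)C(=O)CO[Si](C)(C)C(C)(C)C | intermediate
4 | S-tert-butyl ethanethioate | CC(=O)SC(C)(C)C | starting material
5 | tert-butyl 1-[(trimethylsilyl)oxy]ethenyl sulfide | C=C(O[Si](C)(C)C)SC(C)(C)C | intermediate
6 | methyl (2S)-4-(tert-butylsulfanyl)-2-({[tert-butyl(dimethyl)silyl]oxy}methyl)-4-oxo-2-[(trimethylsilyl)oxy]butanoate | COC(=O)[C@@](O[Si](C)(C)C)(CO[Si](C)(C)C(C)(C)C)CC(=O)SC(C)(C)C | intermediate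
7 | methyl (2S)-4-(tert-butylsulfanyl)-2-hydroxy-2-(hydroxymethyl)-4-oxobutanoate | COC(=O)[C@@](O)(CO)CC(=O)SC(C)(C)C | intermediate
8 | methyl (3S)-3-hydroxy-5-oxooxolane-3-carboxylate | COC(=O)[C@@]1(O)COC(=O)C1 | intermediate
9 | methyl (3S,4S)-3-hydroxy-4-(hydroxymethyl)-5-oxooxolane-3-carboxylate | COC(=O)[C@@]1(O)COC(=O)[C@H]1CO | intermediate
10 | (1S,5S)-1-hydroxy-3,7-dioxabicyclo[3.3.0]octane-2,6-dione | O=C1OC[C@@]2(O)[C@@H]1COC2=O | intermediate
11 | 1-(benzyloxy)-4-bromo-2-methoxybenzene | COc1cc(Br)ccc1OCc1ccccc1 | starting material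
12 | [4-(benzyloxy)-3-methoxyphenyl]lithium | COc1cc([Li])ccc1OCc1ccccc1 | intermediate
13 | (1S,5S)-2,6-bis[4-(benzyloxy)-3-methoxyphenyl]-3,7-dioxabicyclo[3.3.0]octane-1,2,6-triol (anomer mixture at C-2 and C-6) | COc1cc(C2(O)OC[C@@]3(O)[C@@H]2COC3(O)c2ccc(OCc4ccccc4)c(OC)c2)ccc1OCc1ccccc1 | intermediate
14 | (1S,2S,5R,6R)-2,6-bis[4-(benzyloxy)-3-methoxyphenyl]-3,7-dioxabicyclo[3.3.0]octan-1-ol | COc1cc([C@@H]2OC[C@@]3(O)[C@@H]2CO[C@H]3c2ccc(OCc4ccccc4)c(OC)c2)ccc1OCc1ccccc1 | intermediate
15 | (1S,2S,5R,6R)-2,6-bis(4-hydroxy-3-methoxyphenyl)-3,7-dioxabicyclo[3.3.0]octan-1-ol | COc1cc([C@@H]2OC[C@@]3(O)[C@@H]2CO[C@H]3c2ccc(O)c(OC)c2)ccc1O | target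

**Totals**

Total steps: 8. Longest linear sequence: 7 (steps 1, 2, 4, 5, 6, 7, 8).

**Steps most likely to fail**

Step 7. What may go wrong: loss of facial control at C-2, which sits beside the tertiary carbinol; acid-induced opening of the new benzylic ethers with epimerisation to exo aryl groups; ionisation or migration at the tertiary carbinol when two cations are generated together. The fallback sets out from 10 and comes back at 14, treating one lactone at a time. Two equivalents of aryllithium 12 (one is consumed by the OH) are added to 10 at −78 °C. The carbonyl next to the lithium alkoxide is deactivated, so addition should occur at C-6 only and give (1S,5S)-6-[4-(benzyloxy)-3-methoxyphenyl]-1,6-dihydroxy-3,7-dioxabicyclo[3.3.0]octan-2-one F3. Et3SiH/BF3·OEt2 at −78 °C reduces this single lactol to (1S,5R,6R)-6-[4-(benzyloxy)-3-methoxyphenyl]-1-hydroxy-3,7-dioxabicyclo[3.3.0]octan-2-one F4. A second addition of 12 gives (1S,5R,6R)-2,6-bis[4-(benzyloxy)-3-methoxyphenyl]-3,7-dioxabicyclo[3.3.0]octane-1,2-diol F5. In F5 the endo aryl group at C-6 further shields the concave face, and the same reduction should give 14.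

Step 5. What may go wrong: reversible and unselective capture of monomeric formaldehyde by the dianion (oligomerisation of formaldehyde, retro-aldol of the adduct, attack syn to the alkoxide). The fallback sets out from 8 and comes back at 10. The same dianion is alkylated irreversibly with benzyl chloromethyl ether (Fráter–Seebach alkylation, anti to O–Li) to give methyl (3S,4S)-4-[(benzyloxy)methyl]-3-hydroxy-5-oxooxolane-3-carboxylate F1. Hydrogenolysis (H2, Pd(OH)2/C, EtOAc) frees the primary alcohol (compound 9), which lactonises with catalytic TsOH to 10.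

Step 6. What may go wrong: incomplete addition at the lactone carbonyl next to the lithium alkoxide, competing enolisation at C-5, and ring opening followed by a second addition. The fallback sets out from 10 and comes back at 13. Both lactones are opened with Me2AlN(OMe)Me (from Me3Al and MeNH(OMe)·HCl, CH2Cl2) to give (2S,3S)-2-hydroxy-2,3-bis(hydroxymethyl)-N1,N4-dimethoxy-N1,N4-dimethylbutanediamide F2. Excess aryllithium 12 then adds to both Weinreb amides through chelated tetrahedral intermediates that stop at the ketone stage, and on work-up the diketone triol closes to 13.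

**Further compounds**

F1 | step 5 | methyl (3S,4S)-4-[(benzyloxy)methyl]-3-hydroxy-5-oxooxolane-3-carboxylate | COC(=O)[C@@]1(O)COC(=O)[C@H]1COCc1ccccc1
F2 | step 6 | (2S,3S)-2-hydroxy-2,3-bis(hydroxymethyl)-N1,N4-dimethoxy-N1,N4-dimethylbutanediamide | CON(C)C(=O)[C@@](O)(CO)[C@H](CO)C(=O)N(C)OC
F3 | step 7 | (1S,5S)-6-[4-(benzyloxy)-3-methoxyphenyl]-1,6-dihydroxy-3,7-dioxabicyclo[3.3.0]octan-2-one | COc1cc(C2(O)OC[C@@]3(O)[C@@H]2COC3=O)ccc1OCc1ccccc1
F4 | step 7 | (1S,5R,6R)-6-[4-(benzyloxy)-3-methoxyphenyl]-1-hydroxy-3,7-dioxabicyclo[3.3.0]octan-2-one | COc1cc([C@@H]2OC[C@@]3(O)[C@@H]2COC3=O)ccc1OCc1ccccc1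
F5 | step 7 | (1S,5R,6R)-2,6-bis[4-(benzyloxy)-3-methoxyphenyl]-3,7-dioxabicyclo[3.3.0]octane-1,2-diol | COc1cc([C@@H]2OC[C@@]3(O)[C@@H]2COC3(O)c2ccc(OCc4ccccc4)c(OC)c2)ccc1OCc1ccccc1
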